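The constants were chosen freely; the flask was simulated.

The number I started from was 0.00150 M, the c(living end) the initiator charge gives once each initiator has become a living end.

    free monomer + living end → monomer in chains + living end, rate k1*[living end]*[free monomer] (k1 = 0.25 L mol⁻¹ s⁻¹, Ea1 = 40.0 kJ mol⁻¹)
    free monomer + monomer in chains → side product (k2 = 0.0088 L mol⁻¹ s⁻¹, Ea2 = 69.0 kJ mol⁻¹)
    free monomer + initiator → living end + monomer in chains (k3 = 0.11 L mol⁻¹ s⁻¹, Ea3 = 44.0 kJ mol⁻¹)
    (constants at 40 °C)

common to all: free monomer 0.060 M; initiator 2.5 mol%; time 3.0 h

|  | temperature | remark |
|---|---|---|
| noon | 40 °C |  |
| summer |  | at −10 °C until 50 min, from then on at 40 °C |
| spring | 15 °C |  |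
| dusk | −10 °C |  |

- percent here means free monomer units held: one side product counts as two
- constants are those at 40 °C; use the activation energies for any other temperature

- the best flask by amount of monomer in chains, in percent of the free monomer charged; "all alike" if 1.5 percentage points covers them all (noon / summer / spring / dusk / all alike)
- amount of monomer in chains at the end, in percent of the free monomer charged, noon
- amount of monomer in chains at the end, in percent of the free monomer charged, summer
- amount of monomer in chains at the end, in percent of the free monomer charged, spring
- amount of monomer in chains at the end, in percent of the free monomer charged, dusk

I ranked the lifetimes in spring, from short to long. The initiator, meeting free monomer, lasted about 10.9 min, which is shorter than the run of 3.0 h. So I held c(living end) at its full value, and free monomer fell pseudo-first-order through the chain step, with a lifetime of 2.81 h. The side step came next: with chains holding as much as the charge, it gave free monomer a lifetime of 5.24 h, longer than the chain step's.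

So I counted turns, the run time divided by the chain step's lifetime, which in spring came to 1.07. A count of turns leaves exp(−turns) of the free monomer, and without the side step the rest goes into chains, so I gave spring a ceiling of 65.6%.

Noon had 4.05 turns, which leave about 1.74% of the free monomer. But at noon the side step gained on the chain step, since from the coldest to the hottest flask the side step speeds up 150 times and the chain step 19 times. With chains taken as holding as much as the charge, which is more than they can hold once the side step has a share, the side step's lifetime at noon came to 0.526 h against the chain step's 0.741 h, so this figure was a lower limit and I could not rank the two steps at noon by it. Summer had 2.93 turns after the change, and those ran at noon's temperature. Dusk had 0.219 turns, a ceiling of 19.7%, and its initiator lifetime took a third of the run. I put spring ahead of dusk, while noon and summer held more turns than spring, and how much of those the side step took I could not tell by this count. My reckoning stopped there.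

The forecast went further: spring best, with 45.4% for noon, 45.3% for summer, 52.3% for spring and 15.3% for dusk, its method being that “Dividing the two rate equations gives an analytic link between chains and free monomer”. For spring that gave a figure, 52.3%, where my count gave a ceiling, 65.6%.

The flasks gave 45.4% at noon, 45.2% in summer, 52.0% in spring and 15.3% at dusk, so spring was best. With the side step struck out, spring gave 64.2%, close to the 65.6% that 1.07 turns allow.

A neighbour of spring run at 0 °C, with the same amounts and time, gets 0.427 turns, which leave 65.2% of the free monomer. It ended with 67.3% of the free monomer left and 30.0% in chains.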